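**Strategy**

The flavone is cut at both bonds of the C4 carbonyl of ring C. C4 lies between C4a of ring A and C3, which carries the methoxy group, so it can be delivered as carbon monoxide. One palladium-catalysed carbonylative α-arylation joins it to a ring A ortho-iodophenol silyl ether (iodine at the future C4a, silyl ether on the future C8a oxygen) and a ring B ω-methoxyacetophenone. That operation forms C4a–C4 and C3–C4 and gives the complete carbon skeleton as a 1,3-diketone. Only the C8a oxygen carries a fluoride-labile group, so the later pyranone closure cannot give the 8-methoxy isomer; acetal removal then ends the synthesis.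

Key step: step 8

Remark on the chemistry: the Weinreb amide of methoxyacetic acid is taken as a purchasable building block. The target has no stereocentre; the central carbon of the 1,3-diketones is racemic, epimerisable and erased when ring C becomes aromatic.

**Route**

Step 1
Reactants: 1 2-methoxyresorcinol
Product: 2 2-methoxy-1,3-bis(methoxymethoxy)benzene
Conditions: MOMCl (2.5 equiv), i-Pr2NEt, CH2Cl2, 0 °C to rt
Reagents that add atoms: chloromethyl methyl ether (MOMCl), COCCl
Why: Williamson-type O-alkylation of both phenols by the reactive α-chloro ether under amine base (MOM protection) gives acetals that later withstand organometallic, basic and fluoride conditions.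

Step 2
Reactants: 2 2-methoxy-1,3-bis(methoxymethoxy)benzene
Product: 4 4-methoxy-3,5-bis(methoxymethoxy)phenol, via pinacol arylboronate 3 (not isolated)
Conditions: [Ir(OMe)(cod)]2 (1.5 mol %), 4,4'-di-tert-butyl-2,2'-bipyridine (3 mol %), B2pin2 (1.0 equiv), THF, 80 °C; then NaBO3·4H2O, THF/H2O, rt
Reagents that add atoms: sodium perborate, [Na+].[O-]OB=O (phenol oxygen of 4); bis(pinacolato)diboron, CC1(C)OB(OC1(C)C)B1OC(C)(C)C(C)(C)O1 (boryl group of 3 only)
Why: Sterically governed iridium-catalysed C–H borylation of a 1,2,3-trisubstituted arene should attack the only C–H without an ortho neighbour (C5), and perborate oxidation of the boronate in the same flask converts C–B into C–OH at that carbon, a known one-pot arene-to-phenol sequence to which MOM ethers are inert.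

Step 3
Reactants: 4 4-methoxy-3,5-bis(methoxymethoxy)phenol
Product: 5 2-iodo-4-methoxy-3,5-bis(methoxymethoxy)phenol
Conditions: NIS (1.0 equiv), DMF, −20 °C to 0 °C, dark
Reagents that add atoms: N-iodosuccinimide (NIS), O=C1CCC(=O)N1I
Why: Electrophilic aromatic iodination of a strongly activated phenol, in which the two open positions are symmetry-equivalent and both ortho to the hydroxyl, so one equivalent of an acid-free iodonium source can give only this mono-iodide constitution and leaves the acetals alone.

Step 4
Reactants: 5 2-iodo-4-methoxy-3,5-bis(methoxymethoxy)phenol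
Product: 6 tert-butyl[2-iodo-4-methoxy-3,5-bis(methoxymethoxy)phenoxy]dimethylsilane
Conditions: TBSCl, imidazole, DMF, rt
Reagents that add atoms: tert-butyldimethylsilyl chloride (TBSCl), CC(C)(C)[Si](C)(C)Cl
Why: Imidazole-promoted silylation of a phenol places the only fluoride-labile group of the molecule on the oxygen that is to become O1.

Step 5
Reactants: 7 4-bromophenol; 8 prenyl bromide (1-bromo-3-methylbut-2-ene)
Product: 9 4-bromo-2,6-bis(3-methylbut-2-enyl)phenol
Conditions: NaH (2.2 equiv), toluene, 0 °C to rt; 8 (2.2 equiv)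
Reagents that add atoms: none
Why: ortho-C-alkylation of a sodium phenoxide held as a tight ion pair in a non-polar solvent is a known route to 2,6-diprenyl-4-halophenols, the para position being blocked by bromine and attack at the primary carbon of the allylic bromide giving the normal prenyl group twice.

Step 6
Reactants: 9 4-bromo-2,6-bis(3-methylbut-2-enyl)phenol
Product: 10 5-bromo-2-(methoxymethoxy)-1,3-bis(3-methylbut-2-enyl)benzene
Conditions: NaH, DMF, 0 °C; MOMCl, 0 °C to rt
Reagents that add atoms: chloromethyl methyl ether (MOMCl), COCCl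
Why: O-alkylation of the hindered sodium phenoxide in a dipolar aprotic solvent (MOM protection) removes the acidic proton before halogen–lithium exchange.

Step 7
Reactants: 10 5-bromo-2-(methoxymethoxy)-1,3-bis(3-methylbut-2-enyl)benzene; 11 N,2-dimethoxy-N-methylacetamide
Product: 13 2-methoxy-1-[4-(methoxymethoxy)-3,5-bis(3-methylbut-2-enyl)phenyl]ethanone, via aryllithium 12 (not isolated)
Conditions: n-BuLi (1.05 equiv), THF, −78 °C; then 11, −78 °C to 0 °C; aq NH4Cl
Reagents that add atoms: n-butyllithium, [Li]CCCC (lithium of 12 only; no atom of it remains in 13)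
Why: Bromine–lithium exchange at −78 °C is much faster than deprotonation of the benzylic-allylic methylenes, and the aryllithium adds once to the amide through a chelated tetrahedral intermediate that releases the ketone only on work-up (Weinreb ketone synthesis).

Step 8
Reactants: 6 tert-butyl[2-iodo-4-methoxy-3,5-bis(methoxymethoxy)phenoxy]dimethylsilane; 13 2-methoxy-1-[4-(methoxymethoxy)-3,5-bis(3-methylbut-2-enyl)phenyl]ethanone; 14 carbon monoxide
Product: 16 1-[2-(tert-butyldimethylsilyloxy)-5-methoxy-4,6-bis(methoxymethoxy)phenyl]-2-methoxy-3-[4-(methoxymethoxy)-3,5-bis(3-methylbut-2-enyl)phenyl]propane-1,3-dione (racemic at C2), via sodium enolate 15 (not isolated)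
Conditions: 13 (2.0 equiv), NaN(SiMe3)2 (2.0 equiv), THF, −78 °C to 0 °C; then 6, Pd(dba)2 (5 mol %), 1,3-bis(diphenylphosphino)propane (dppp, 6 mol %), CO (1.5 bar), THF/1,4-dioxane, 80 °C, sealed vessel; aq NH4Cl
Reagents that add atoms: sodium bis(trimethylsilyl)amide, C[Si](C)(C)[N-][Si](C)(C)C.[Na+] (sodium of 15 only; no atom of it remains in 16)
Why: Oxidative addition of the C–I bond of 6 to zerovalent palladium, migratory insertion of CO to give an aroyl complex of divalent palladium, attack of the carbon terminus of enolate 15 on that complex and reductive elimination create C4a–C4 and C3–C4, after which a second equivalent of 15 deprotonates the acidic diketone and so shields it until work-up. The closest known reaction type is the palladium-catalysed carbonylative α-arylation of aryl alkyl ketones with aryl iodides to 1,3-diketones under a chelating diphosphine and about one atmosphere of CO. No ring is closed here, and the one new stereocentre, C2 of the diketone, is left racemic on purpose because it is epimerisable and disappears when ring C is aromatised. The step needs carbonylative coupling to beat direct α-arylation: the aryl–palladium flanked by OTBS and OMOM is too hindered to accept the enolate quickly, insertion of CO moves the metal one atom away from that congestion, and dppp under CO is a poor catalyst for direct arylation. It also needs C- rather than O-acylation, which the sodium enolate chelated through its methoxy oxygen and C–C reductive elimination from the acyl(enolate)palladium favour. The site of acylation on ring A is fixed in advance by the iodine, and using two equivalents of preformed enolate with no free amide base avoids aminocarbonylation.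

Step 9
Reactants: 16 1-[2-(tert-butyldimethylsilyloxy)-5-methoxy-4,6-bis(methoxymethoxy)phenyl]-2-methoxy-3-[4-(methoxymethoxy)-3,5-bis(3-methylbut-2-enyl)phenyl]propane-1,3-dione
Product: 18 3,6-dimethoxy-5,7-bis(methoxymethoxy)-2-[4-(methoxymethoxy)-3,5-bis(3-methylbut-2-enyl)phenyl]chromen-4-one, via free-phenol diketone 17 (not isolated)
Conditions: TBAF/AcOH (1:1, 1.2 equiv), THF, 0 °C to rt; concentrate; then AcOH, 70 °C
Reagents that add atoms: none
Why: Buffered fluoride cleaves the aryl silyl ether alone, and the freed C8a phenol adds to the ring B carbonyl and loses water in warm acetic acid (cyclodehydration of an ortho-hydroxyaryl 1,3-diketone, as in the last stage of Baker–Venkataraman flavone syntheses), which is too weak an acid to open aryl MOM acetals, so closure can occur only through O1 and the racemic centre vanishes as C2=C3 forms.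

Step 10
Reactants: 18 3,6-dimethoxy-5,7-bis(methoxymethoxy)-2-[4-(methoxymethoxy)-3,5-bis(3-methylbut-2-enyl)phenyl]chromen-4-one
Product: 19 5,7-dihydroxy-2-[4-hydroxy-3,5-bis(3-methylbut-2-enyl)phenyl]-3,6-dimethoxychromen-4-one
Conditions: HCl (about 1 M in MeOH), THF co-solvent, rt to 40 °C
Reagents that add atoms: none
Why: Acid-catalysed acetal exchange with methanol frees the three phenols as dimethoxymethane, and dilute acid at mild temperature is the usual way to unmask MOM-protected prenylated flavonoids without closing an ortho-prenyl phenol to a chroman.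

**Compound list**

1 | 2-methoxyresorcinol (2-methoxybenzene-1,3-diol) | COc1c(O)cccc1O | starting material
2 | 2-methoxy-1,3-bis(methoxymethoxy)benzene | COCOc1cccc(OCOC)c1OC | intermediate
3 | 2-[4-methoxy-3,5-bis(methoxymethoxy)phenyl]-4,4,5,5-tetramethyl-1,3,2-dioxaborolane (formed in the flask) | COCOc1cc(B2OC(C)(C)C(C)(C)O2)cc(OCOC)c1OC | intermediate
4 | 4-methoxy-3,5-bis(methoxymethoxy)phenol | COCOc1cc(O)cc(OCOC)c1OC | intermediate
5 | 2-iodo-4-methoxy-3,5-bis(methoxymethoxy)phenol | COCOc1cc(O)c(I)c(OCOC)c1OC | intermediate
6 | tert-butyl[2-iodo-4-methoxy-3,5-bis(methoxymethoxy)phenoxy]dimethylsilane | CC(C)(C)[Si](C)(C)Oc1cc(OCOC)c(OC)c(OCOC)c1I | intermediate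
7 | 4-bromophenol | Oc1ccc(Br)cc1 | starting material
8 | prenyl bromide (1-bromo-3-methylbut-2-ene) | CC(C)=CCBr | starting material
9 | 4-bromo-2,6-bis(3-methylbut-2-enyl)phenol | CC(C)=CCc1cc(Br)cc(CC=C(C)C)c1O | intermediate
10 | 5-bromo-2-(methoxymethoxy)-1,3-bis(3-methylbut-2-enyl)benzene | COCOc1c(CC=C(C)C)cc(Br)cc1CC=C(C)C | intermediate
11 | N,2-dimethoxy-N-methylacetamide | COCC(=O)N(C)OC | starting material
12 | [4-(methoxymethoxy)-3,5-bis(3-methylbut-2-enyl)phenyl]lithium (formed in the flask) | [Li]c1cc(CC=C(C)C)c(OCOC)c(CC=C(C)C)c1 | intermediate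
13 | 2-methoxy-1-[4-(methoxymethoxy)-3,5-bis(3-methylbut-2-enyl)phenyl]ethanone | COCC(=O)c1cc(CC=C(C)C)c(OCOC)c(CC=C(C)C)c1 | intermediate
14 | carbon monoxide | [C-]#[O+] | starting material
15 | sodium (Z)-2-methoxy-1-[4-(methoxymethoxy)-3,5-bis(3-methylbut-2-enyl)phenyl]ethen-1-olate (formed in the flask; Z geometry expected from sodium chelation, of no consequence) | CO/C=C(\[O-])c1cc(CC=C(C)C)c(OCOC)c(CC=C(C)C)c1.[Na+] | intermediate
16 | 1-[2-(tert-butyldimethylsilyloxy)-5-methoxy-4,6-bis(methoxymethoxy)phenyl]-2-methoxy-3-[4-(methoxymethoxy)-3,5-bis(3-methylbut-2-enyl)phenyl]propane-1,3-dione (racemic at C2) | CC(C)(C)[Si](C)(C)Oc1cc(OCOC)c(OC)c(OCOC)c1C(=O)C(OC)C(=O)c1cc(CC=C(C)C)c(OCOC)c(CC=C(C)C)c1 | intermediate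
17 | 1-[2-hydroxy-5-methoxy-4,6-bis(methoxymethoxy)phenyl]-2-methoxy-3-[4-(methoxymethoxy)-3,5-bis(3-methylbut-2-enyl)phenyl]propane-1,3-dione (racemic at C2; formed in the flask, in equilibrium with its cyclic hemiketal) | COCOc1cc(O)c(C(=O)C(OC)C(=O)c2cc(CC=C(C)C)c(OCOC)c(CC=C(C)C)c2)c(OCOC)c1OC | intermediate
18 | 3,6-dimethoxy-5,7-bis(methoxymethoxy)-2-[4-(methoxymethoxy)-3,5-bis(3-methylbut-2-enyl)phenyl]chromen-4-one | COCOc1cc2oc(-c3cc(CC=C(C)C)c(OCOC)c(CC=C(C)C)c3)c(OC)c(=O)c2c(OCOC)c1OC | intermediate
19 | 5,7-dihydroxy-2-[4-hydroxy-3,5-bis(3-methylbut-2-enyl)phenyl]-3,6-dimethoxychromen-4-one (CNP0236361.0) | COc1c(O)cc2oc(-c3cc(CC=C(C)C)c(O)c(CC=C(C)C)c3)c(OC)c(=O)c2c1O | target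

**Step count**

Total: 10 steps. Longest linear sequence: 7 steps (steps 1, 2, 3, 4, 8, 9, 10); the ring B branch (steps 5, 6, 7) joins at step 8.

**Steps most likely to fail, with fallbacks**

Step 8. The oxidative addition or the CO insertion may stall at the electron-rich, doubly ortho-substituted iodide and end in hydrodeiodination. Direct α-arylation or O-acylation may compete with the carbonylative C-acylation, and the basic medium may transfer the silyl group. The fallback sets out from 6 and returns at 16, and it builds the same two bonds without palladium. Iodine–magnesium exchange of 6 with i-PrMgCl·LiCl (THF, −20 °C) gives [2-(tert-butyldimethylsilyloxy)-5-methoxy-4,6-bis(methoxymethoxy)phenyl]magnesium chloride F1. Formylation of this with DMF gives 2-(tert-butyldimethylsilyloxy)-5-methoxy-4,6-bis(methoxymethoxy)benzaldehyde F2. Ketone 13 is deprotonated with LiN(i-Pr)2 (THF, −78 °C) to lithium (Z)-2-methoxy-1-[4-(methoxymethoxy)-3,5-bis(3-methylbut-2-enyl)phenyl]ethen-1-olate F3. Aldol addition of this enolate to the aldehyde, quenched cold to prevent silyl migration to the new alkoxide, gives 3-[2-(tert-butyldimethylsilyloxy)-5-methoxy-4,6-bis(methoxymethoxy)phenyl]-3-hydroxy-2-methoxy-1-[4-(methoxymethoxy)-3,5-bis(3-methylbut-2-enyl)phenyl]propan-1-one F4 as a mixture of racemic diastereomers. Oxidation of the secondary alcohol with Dess–Martin periodinane (NaHCO3, CH2Cl2) gives 16.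

Step 10. While the acetals are cleaved, the protic acid may protonate the prenyl double bonds. This would lead to ring closure onto the neighbouring 4'-oxygen or to addition of solvent. The fallback sets out from 18 and returns at 19, and it avoids Brønsted acid altogether. Treatment of 18 with TMSOTf and 2,2'-bipyridyl (CH2Cl2/MeCN, 0 °C) converts aryl MOM ethers into aryl silyl ethers by transfer of the methoxymethyl group to the pyridine nitrogen. The product is 3,6-dimethoxy-5,7-bis(trimethylsilyloxy)-2-[3,5-bis(3-methylbut-2-enyl)-4-(trimethylsilyloxy)phenyl]chromen-4-one F5, and its labile silyl ethers are hydrolysed on neutral aqueous work-up to 19.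

Step 5. O-alkylation may compete with C-alkylation, and the second ortho-alkylation may remain incomplete, so that the conversion to the 2,6-dialkylated phenol is low. The fallback sets out from 7 and returns at 10, bypassing 9, and it installs both prenyl groups by cross-coupling. Iodination of 7 at both ortho positions (NIS, 2.1 equiv, cat. TsOH, MeCN) gives 4-bromo-2,6-diiodophenol F6. Protection (MOMCl, i-Pr2NEt, CH2Cl2) gives 5-bromo-1,3-diiodo-2-(methoxymethoxy)benzene F7. A double Stille coupling with tributyl(3-methylbut-2-enyl)stannane (Pd(PPh3)4, DMF, 80 °C) then gives 10; the two C–I bonds undergo oxidative addition well before the C–Br bond, and the stannane transfers the linear prenyl group.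

**Further compounds**

F1 | step 8 | [2-(tert-butyldimethylsilyloxy)-5-methoxy-4,6-bis(methoxymethoxy)phenyl]magnesium chloride | CC(C)(C)[Si](C)(C)Oc1cc(OCOC)c(OC)c(OCOC)c1[Mg]Cl
F2 | step 8 | 2-(tert-butyldimethylsilyloxy)-5-methoxy-4,6-bis(methoxymethoxy)benzaldehyde | CC(C)(C)[Si](C)(C)Oc1cc(OCOC)c(OC)c(OCOC)c1C=O
F3 | step 8 | lithium (Z)-2-methoxy-1-[4-(methoxymethoxy)-3,5-bis(3-methylbut-2-enyl)phenyl]ethen-1-olate | CO/C=C(\[O-])c1cc(CC=C(C)C)c(OCOC)c(CC=C(C)C)c1.[Li+]
F4 | step 8 | 3-[2-(tert-butyldimethylsilyloxy)-5-methoxy-4,6-bis(methoxymethoxy)phenyl]-3-hydroxy-2-methoxy-1-[4-(methoxymethoxy)-3,5-bis(3-methylbut-2-enyl)phenyl]propan-1-one (mixture of racemic diastereomers) | CC(C)(C)[Si](C)(C)Oc1cc(OCOC)c(OC)c(OCOC)c1C(O)C(OC)C(=O)c1cc(CC=C(C)C)c(OCOC)c(CC=C(C)C)c1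
F5 | step 10 | 3,6-dimethoxy-5,7-bis(trimethylsilyloxy)-2-[3,5-bis(3-methylbut-2-enyl)-4-(trimethylsilyloxy)phenyl]chromen-4-one | COc1c(O[Si](C)(C)C)cc2oc(-c3cc(CC=C(C)C)c(O[Si](C)(C)C)c(CC=C(C)C)c3)c(OC)c(=O)c2c1O[Si](C)(C)C
F6 | step 5 | 4-bromo-2,6-diiodophenol | Oc1c(I)cc(Br)cc1I
F7 | step 5 | 5-bromo-1,3-diiodo-2-(methoxymethoxy)benzene | COCOc1c(I)cc(Br)cc1I
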